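## The problem

Compound 19 is a benzofuran-2,6-dione in which a five-membered lactone (O1, C2, C3) is fused across C3a–C7a to a six-membered carbocycle. The exocyclic C3=C3a bond and the C6 ketone stand para to each other and make the bicycle a para-quinone methide. All six carbons of the carbocycle are substituted (phenyl at C4 and C7, methoxy at C5, ketone at C6, lactone oxygen at C7a, methide at C3a) and C3 carries the 4-hydroxyphenyl ring, so the ring is crowded and the order in which substituents arrive matters. The target has no stereocentre. In the 2(3H)-one precursors C3 is a stereocentre, but it is α to the lactone carbonyl and doubly benzylic, so it is carried racemic, steers nothing and is erased in the final oxidation. The sensitive functions are the quinone methide (electrophilic at C3, with the C5 methoxy as a vinylogous ester), the aryl lactone (opened by hydroxide or alkoxide), the acidic C3–H of the reduced lactones (enolate chemistry, autoxidation) and the free phenol, which in 19 is a vinylogous acid. The quinone methide is therefore best formed last, by dehydrogenating a 6-hydroxy lactone, and this requires that O6 be distinguishable from the O5 methyl ether from the start. A late twofold arylation is possible because C4 and C7 lie para to each other and are the only carbons of the carbocycle bearing neither oxygen nor a lactone bond. Each is ortho to an alkoxy group, so in a 5,6-dialkoxybenzofuranone they are the only free positions of an electron-rich ring, open to bromination and then to cross-coupling.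

## Retrosynthesis

**19 ⇒ 18.** No skeletal bond is cut. The C3=C3a/C6=O unit of 19 is taken back to the C3–H and O6–H of the 6-hydroxy lactone 18. This keeps the quinone methide away from every reagent except the final oxidant. The neighbouring option, ionising a C3 leaving group with loss of an O6 methyl, would require one of two very similar, twisted methyl ethers to be cleaved and would put a base-labile ester cleavage after the quinone methide. Compound 18 is an ordinary aromatic lactone. The forward step needs only a two-electron oxidant that stops at the quinone methide.

**18 ⇒ 17 ⇒ 15.** The O6–isopropyl and the O4'–pivaloyl bonds are cut. O6 is carried as an isopropyl ether because it must stay an activating ether for the bromination, survive the coupling, and leave with BCl3 while the O5 methyl stays. The pendant phenol is carried as a pivalate because an acyl group deactivates that ring towards bromine and is inert to palladium and to phosphate. The pivalate is removed first (15 to 17, through the ring-opened methyl ester 16, which is reclosed with acid). In this way the base meets a compound whose O6 is still capped, and the oxygen-sensitive 18 appears only one step before the end.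

**15 ⇒ 12 + 13.** The C4–phenyl and C7–phenyl bonds are cut together, leading to dibromide 12 and two equivalents of phenylboronic acid 13, with the mono-coupled bromide 14 as the link. Making the two aryl–aryl bonds this late means that all earlier chemistry runs on an uncrowded ring. The opposite order would force the lactone annulation onto a carbon wedged between a hydroxyl and a phenyl group of a twisted terphenyl. The forward reaction must couple two di-ortho-substituted bromides without letting the lactone enolate, the lactone or the pivalate interfere.

**12 ⇒ 10 ⇒ 8 + 9.** The two C–Br bonds are cut, then the pivaloyl group (from pivaloyl chloride 9). In 10 the positions C4 and C7 are the only free ones of the dialkoxy ring, and the pendant ring is an aryl ester, so regiochemistry needs no directing device. Monobromide 11 is the intermediate. The forward reaction must avoid the enolisable C3–H.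

**8 ⇒ 5 + 6.** The C3–C3a bond and the O1–C2 bond are cut, giving phenol 5 and racemic 4-hydroxymandelic acid 6 (through hydroxy acid 7). This acid-catalysed condensation builds the whole lactone with its aryl group in one operation. The position of attack on 5 is ortho to the hydroxyl and para to the isopropoxy group, the most nucleophilic and least hindered carbon. The stereocentre at C3 need not be controlled.

**5 ⇒ 3 ⇒ 1 + 2.** The phenol oxygen of 5 is traced to the formyl group of aldehyde 3 (Baeyer–Villiger oxidation through formate 4), and the isopropyl ether to isovanillin 1 and 2-bromopropane 2. Isovanillin already has the methoxy and hydroxy groups in the required 1,2-relationship and distinguishes the two oxygens.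

## Roads not taken

**Alternative 1:** The cut is the O1–C7a bond. Catechol acid A2 would be oxidised at an anode to its ortho-quinone; the carboxylate would add to C7a to close the lactone, and further oxidation would give the 5-hydroxy quinone methide A1.
- Merits: the lactone and the quinone methide arise in one protecting-group-free oxidative operation, without a transition metal.
- Weak points: A1 lacks the O5 methyl, and methylation would have to distinguish the acidic O5–H from the pendant phenol, itself a vinylogous acid. A2 is already a fully arylated terphenyl, so the aryl–aryl bonds must be made earlier and without the benefit of the lactone. The catechol lactone formed first and A1 itself are easier to oxidise than A2, and the pendant phenol competes at the electrode.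
- Comparison: this road is better in end-game economy, with no separate deprotections. The chosen plan sets against it an O5 methyl present from isovanillin and no need ever to tell two acidic hydroxyls apart.

**Alternative 2:** The cut is the C3a–C7a bond of the carbocycle. Heating cyclobutenone A4 would open it to a dienylketene whose six-electron electrocyclisation and enolisation give phenol A3, with the substituents of C4 to C7 placed by construction. Condensation of A3 with 6 at its one free ortho position, dealkylation and oxidation would then lead to 19.
- Merits: the regiochemistry of the whole ring is fixed by squaric ester chemistry, O6 and O5 are differentiated from the outset, and no lactone with an acidic C3–H is present when the phenyl groups arrive. In these respects this road is better than the chosen plan, which relies on electrophilic bromination and on a coupling beside an enolisable lactone.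
- Weak points: A4 needs successive organolithium additions at low temperature and O-methylation of a tertiary alkoxide. The lactone annulation of A3 must alkylate a carbon flanked by the hydroxyl and the C4 phenyl in a less nucleophilic ring.
- Comparison: the chosen plan sets against it cheap aromatic starting materials, a Friedel–Crafts annulation on an unhindered carbon, and both phenyl groups from one catalytic operation.

**Alternative 3:** The cuts are the C2–C3 and C2–O1 bonds. The ortho-hydroxybenzhydrol A6 would be carbonylated under Pd(OAc)2 and a bisphosphine, the inserted carbon bonding to C3 and O1 to give lactone A5.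
- Merits: the C3–aryl bond comes from a simple carbonyl addition, and the benzyl ether can be removed by hydrogenolysis before oxidation.
- Weak points: A6 is again the complete terphenyl, so the arylation problem is only moved forward. Ionisation of the crowded diaryl carbinol gives an ortho-quinone methide that can dimerise or be reduced before carbonylation. A5 carries two methyl ethers, so selective unmasking of O6 is unsolved. Pressure equipment is needed.
- Comparison: this road has no advantage in step count. The chosen plan closes the lactone by a plain acid condensation and has the O6/O5 distinction built in.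

Key step: step 6

Remark: 19 is drawn as the 6-oxo quinone methide; the form with a quinoid pendant ring and a C6 hydroxyl is its prototropic tautomer, so step 9 is taken to deliver the same compound. All compounds with an sp3 C3 are racemic.

## Route

Step 1
Reactants: 1 isovanillin (3-hydroxy-4-methoxybenzaldehyde); 2 2-bromopropane
Product: 3 4-methoxy-3-(propan-2-yloxy)benzaldehyde
Conditions: K2CO3, DMF, 70 °C
Reagents that add atoms: none
Why: Williamson etherification; the phenoxide of 1 displaces bromide from the secondary halide, the aldehyde is inert to K2CO3, and an excess of 2 makes up for loss by elimination.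

Step 2
Reactants: 3 4-methoxy-3-(propan-2-yloxy)benzaldehyde
Product: 5 4-methoxy-3-(propan-2-yloxy)phenol, via aryl formate 4 (not isolated)
Conditions: mCPBA, CH2Cl2, 0 °C to rt; then K2CO3 (cat.), MeOH, rt
Reagents that add atoms: mCPBA (3-chloroperoxybenzoic acid), OOC(=O)c1cccc(Cl)c1
Why: Baeyer–Villiger (Dakin-type) oxidation; the electron-rich aryl group, para to the methoxy group, migrates in the Criegee adduct to give formate 4, which is transesterified to the phenol by carbonate in methanol without touching the ethers.

Step 3
Reactants: 5 4-methoxy-3-(propan-2-yloxy)phenol; 6 racemic 4-hydroxymandelic acid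
Product: 8 3-(4-hydroxyphenyl)-5-methoxy-6-(propan-2-yloxy)-1-benzofuran-2(3H)-one (racemic), via Friedel–Crafts hydroxy acid 7 (not isolated)
Conditions: TsOH·H2O (10 mol%), AcOH, 80 °C; 5 in excess (1.5 equiv)
Reagents that add atoms: none
Why: Acid-catalysed Friedel–Crafts hydroxyalkylation and lactonisation of a phenol with a mandelic acid; 6 ionises to a para-hydroxybenzylic cation that attacks C6 of 5 (ortho to the hydroxyl, para to the isopropoxy group, unhindered) to give 7, whose ortho-hydroxy acid closes the five-membered lactone. The excess of the more nucleophilic 5 should suppress self-alkylation of 6, and C3 forms racemic, which is all the route needs.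

Step 4
Reactants: 8 3-(4-hydroxyphenyl)-5-methoxy-6-(propan-2-yloxy)-1-benzofuran-2(3H)-one; 9 pivaloyl chloride
Product: 10 4-[5-methoxy-2-oxo-6-(propan-2-yloxy)-2,3-dihydro-1-benzofuran-3-yl]phenyl 2,2-dimethylpropanoate (racemic)
Conditions: pyridine, CH2Cl2, 0 °C to rt
Reagents that add atoms: none
Why: Phenol acylation through the N-acylpyridinium salt; pyridine is too weak a base to enolise the lactone, so acylation at the C2 enol oxygen is not expected. The pivalate deactivates the pendant ring for step 5 and is inert to palladium in step 6.

Step 5
Reactants: 10 4-[5-methoxy-2-oxo-6-(propan-2-yloxy)-2,3-dihydro-1-benzofuran-3-yl]phenyl 2,2-dimethylpropanoate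
Product: 12 4-[4,7-dibromo-5-methoxy-2-oxo-6-(propan-2-yloxy)-2,3-dihydro-1-benzofuran-3-yl]phenyl 2,2-dimethylpropanoate (racemic), via 7-bromo lactone 11 (not isolated)
Conditions: NBS (2.2 equiv), MeCN, 0 to 50 °C, dark; aq. Na2S2O3 wash
Reagents that add atoms: N-bromosuccinimide, BrN1C(=O)CCC1=O
Why: Electrophilic aromatic bromination with NBS in a polar aprotic solvent; C4 and C7 are the only free positions of the dialkoxy ring and each is ortho to an alkoxy group, whereas the pendant ring is a deactivated aryl ester. The first bromine is expected at C7, flanked only by oxygen substituents, and the second at C4 beside the C3 aryl group; either order converges on 12. Neutral conditions in the dark should avoid enol or radical bromination at C3.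

Step 6
Reactants: 12 4-[4,7-dibromo-5-methoxy-2-oxo-6-(propan-2-yloxy)-2,3-dihydro-1-benzofuran-3-yl]phenyl 2,2-dimethylpropanoate; 13 phenylboronic acid (3.5 equiv)
Product: 15 4-[5-methoxy-2-oxo-4,7-diphenyl-6-(propan-2-yloxy)-2,3-dihydro-1-benzofuran-3-yl]phenyl 2,2-dimethylpropanoate (racemic), via 4-bromo-7-phenyl lactone 14 (not isolated)
Conditions: Pd(OAc)2 (5 mol%), SPhos (10 mol%), K3PO4 (finely ground, 5 equiv), toluene, 90 °C, argon; then dilute aq. HCl
Reagents that add atoms: none
Why: Pd(OAc)2 is reduced in the flask to zerovalent palladium carrying the bulky dialkylbiarylphosphine; this adds oxidatively into a C–Br bond, the phosphate-activated phenylboronate transmetalates to the arylpalladium bromide (divalent palladium), and reductive elimination forms the aryl–aryl bond, after which the cycle repeats at the second bromide. The closest known reaction type is the twofold Suzuki–Miyaura coupling of di-ortho-substituted, electron-rich aryl bromides with Pd(OAc)2 and SPhos. C7–Br, flanked by two inductively withdrawing oxygens, should react first to give 14; C4–Br is shielded by the C3 aryl group and is made more electron-rich whenever C3 is deprotonated, but either order converges on 15. No ring is closed and no stereocentre is formed; C3 stays racemic and is planarised in step 9. The step needs C–Br insertion to be preferred over the aryl pivalate and lactone C–O bonds, which palladium with this ligand does not cleave. It also needs aryl–aryl coupling to outrun α-arylation of the C3 enolate: that process would have to join a di-ortho-substituted arylpalladium to a tertiary carbon to make a quaternary centre, whereas transmetalation with an excess of the small boronate is fast. Running without added water or hydroxide spares the lactone and the pivalate from saponification, and the acidic quench reprotonates C3 and recloses any lactone that opened. Exclusion of oxygen prevents oxidation of the enolate.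

Step 7
Reactants: 15 4-[5-methoxy-2-oxo-4,7-diphenyl-6-(propan-2-yloxy)-2,3-dihydro-1-benzofuran-3-yl]phenyl 2,2-dimethylpropanoate
Product: 17 3-(4-hydroxyphenyl)-5-methoxy-4,7-diphenyl-6-(propan-2-yloxy)-1-benzofuran-2(3H)-one (racemic), via ring-opened methyl ester 16 (not isolated)
Conditions: NaOMe, MeOH/THF, rt, argon; then aq. HCl; TsOH (cat.), toluene, 80 °C
Reagents that add atoms: none
Why: Methoxide cleaves the aryl pivalate by transesterification and opens the aryl lactone to methyl ester 16; acid then recloses the five-membered lactone with loss of methanol (acid-catalysed lactonisation of an ortho-hydroxyphenylacetate). Both ethers are inert to the two stages.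

Step 8
Reactants: 17 3-(4-hydroxyphenyl)-5-methoxy-4,7-diphenyl-6-(propan-2-yloxy)-1-benzofuran-2(3H)-one
Product: 18 6-hydroxy-3-(4-hydroxyphenyl)-5-methoxy-4,7-diphenyl-1-benzofuran-2(3H)-one (racemic)
Conditions: BCl3 (4 equiv), CH2Cl2, −78 to 0 °C; then H2O, under argon
Reagents that add atoms: none
Why: Lewis-acid dealkylation of an aryl isopropyl ether; BCl3 binds the ether oxygen and the secondary alkyl group leaves as 2-chloropropane, while the methyl ether, with no chelating ortho carbonyl, should be retained at low temperature. The lactone meets no nucleophile and should stay closed; 18 is handled under argon because it is easily oxidised.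

Step 9
Reactants: 18 6-hydroxy-3-(4-hydroxyphenyl)-5-methoxy-4,7-diphenyl-1-benzofuran-2(3H)-one
Product: 19 3-(4-hydroxyphenyl)-5-methoxy-4,7-diphenyl-1-benzofuran-2,6-dione
Conditions: DDQ (1.05 equiv), CH2Cl2, 0 °C to rt
Reagents that add atoms: none
Why: Dehydrogenation of a para-hydroxybenzylic C–H to a para-quinone methide with DDQ (fuchsone-type oxidation); hydride leaves the doubly benzylic C3, whose cation is stabilised by the C6 hydroxyl para to C3a, and loss of the O6 proton gives the C3=C3a/C6=O system. No further oxidisable C–H remains, and the racemic stereocentre disappears.

## Compound list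

1 | isovanillin (3-hydroxy-4-methoxybenzaldehyde) | COc1ccc(C=O)cc1O | starting material
2 | 2-bromopropane | CC(C)Br | starting material
3 | 4-methoxy-3-(propan-2-yloxy)benzaldehyde | COc1ccc(C=O)cc1OC(C)C | intermediate
4 | 4-methoxy-3-(propan-2-yloxy)phenyl formate (formed in step 2, not isolated) | COc1ccc(OC=O)cc1OC(C)C | intermediate
5 | 4-methoxy-3-(propan-2-yloxy)phenol | COc1ccc(O)cc1OC(C)C | intermediate
6 | racemic 4-hydroxymandelic acid | OC(C(=O)O)c1ccc(O)cc1 | starting material
7 | 2-[2-hydroxy-5-methoxy-4-(propan-2-yloxy)phenyl]-2-(4-hydroxyphenyl)acetic acid (racemic; formed in step 3, not isolated) | COc1cc(C(C(=O)O)c2ccc(O)cc2)c(O)cc1OC(C)C | intermediate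
8 | 3-(4-hydroxyphenyl)-5-methoxy-6-(propan-2-yloxy)-1-benzofuran-2(3H)-one (racemic) | COc1cc2c(cc1OC(C)C)OC(=O)C2c1ccc(O)cc1 | intermediate
9 | pivaloyl chloride | CC(C)(C)C(Cl)=O | starting material
10 | 4-[5-methoxy-2-oxo-6-(propan-2-yloxy)-2,3-dihydro-1-benzofuran-3-yl]phenyl 2,2-dimethylpropanoate (racemic) | COc1cc2c(cc1OC(C)C)OC(=O)C2c1ccc(OC(=O)C(C)(C)C)cc1 | intermediate
11 | 4-[7-bromo-5-methoxy-2-oxo-6-(propan-2-yloxy)-2,3-dihydro-1-benzofuran-3-yl]phenyl 2,2-dimethylpropanoate (racemic; formed in step 5, not isolated) | COc1cc2c(c(Br)c1OC(C)C)OC(=O)C2c1ccc(OC(=O)C(C)(C)C)cc1 | intermediate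
12 | 4-[4,7-dibromo-5-methoxy-2-oxo-6-(propan-2-yloxy)-2,3-dihydro-1-benzofuran-3-yl]phenyl 2,2-dimethylpropanoate (racemic) | COc1c(Br)c2c(c(Br)c1OC(C)C)OC(=O)C2c1ccc(OC(=O)C(C)(C)C)cc1 | intermediate
13 | phenylboronic acid | OB(O)c1ccccc1 | starting material
14 | 4-[4-bromo-5-methoxy-2-oxo-7-phenyl-6-(propan-2-yloxy)-2,3-dihydro-1-benzofuran-3-yl]phenyl 2,2-dimethylpropanoate (racemic; formed in step 6, not isolated) | COc1c(Br)c2c(c(-c3ccccc3)c1OC(C)C)OC(=O)C2c1ccc(OC(=O)C(C)(C)C)cc1 | intermediate
15 | 4-[5-methoxy-2-oxo-4,7-diphenyl-6-(propan-2-yloxy)-2,3-dihydro-1-benzofuran-3-yl]phenyl 2,2-dimethylpropanoate (racemic) | COc1c(-c3ccccc3)c2c(c(-c3ccccc3)c1OC(C)C)OC(=O)C2c1ccc(OC(=O)C(C)(C)C)cc1 | intermediate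
16 | methyl 2-[2-hydroxy-5-methoxy-3,6-diphenyl-4-(propan-2-yloxy)phenyl]-2-(4-hydroxyphenyl)acetate (racemic; formed in step 7, not isolated) | COC(=O)C(c1ccc(O)cc1)c1c(O)c(-c2ccccc2)c(OC(C)C)c(OC)c1-c1ccccc1 | intermediate
17 | 3-(4-hydroxyphenyl)-5-methoxy-4,7-diphenyl-6-(propan-2-yloxy)-1-benzofuran-2(3H)-one (racemic) | COc1c(-c3ccccc3)c2c(c(-c3ccccc3)c1OC(C)C)OC(=O)C2c1ccc(O)cc1 | intermediate
18 | 6-hydroxy-3-(4-hydroxyphenyl)-5-methoxy-4,7-diphenyl-1-benzofuran-2(3H)-one (racemic) | COc1c(-c3ccccc3)c2c(c(-c3ccccc3)c1O)OC(=O)C2c1ccc(O)cc1 | intermediate
19 | 3-(4-hydroxyphenyl)-5-methoxy-4,7-diphenyl-1-benzofuran-2,6-dione | COC1=C(c2ccccc2)C2=C(c3ccc(O)cc3)C(=O)OC2=C(c2ccccc2)C1=O | target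

## Step count and risks

Total step count: 9. Longest linear sequence: 9 steps (1 to 19).

**Step 6 (key step).** The most likely failure is stalling after the first coupling: oxidative addition at the crowded C4–Br, made more electron-rich when C3 is deprotonated, may be slow enough for protodebromination to take over. Enolate formation under phosphate may also open the lactone or lead to oxidative coupling at C3. The fallback sets out from 12 and removes the acidic lactone before the coupling. Methanolysis with NaOMe in MeOH opens the lactone and removes the pivalate to give methyl 2-[3,6-dibromo-2-hydroxy-5-methoxy-4-(propan-2-yloxy)phenyl]-2-(4-hydroxyphenyl)acetate F1, whose ester α-C–H is no longer acidic enough to interfere. Twofold Suzuki–Miyaura coupling of F1 with 13 under Pd(OAc)2, SPhos and aqueous K3PO4, which tolerates free phenols, gives 16. The fallback returns to the route at 16, which the acid stage of step 7 closes to 17.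

**Step 5.** The second bromination, on a ring already deactivated by the first bromine, may become slower than bromination at C3 through the enol or attack on the pendant ring at the temperature it requires. The fallback sets out from 10 and alternates bromination and coupling. One equivalent of NBS gives 11, which is isolated and coupled with 13 under the conditions of step 6 to give 4-[5-methoxy-2-oxo-7-phenyl-6-(propan-2-yloxy)-2,3-dihydro-1-benzofuran-3-yl]phenyl 2,2-dimethylpropanoate F2. In F2 the remaining position C4 is para to a phenyl group instead of a bromine and should brominate more readily, giving 14. The fallback returns to the route at 14, which is coupled again to 15. If the first bromine enters at C4 instead, the same alternation applies in mirror order.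

**Step 3.** Compound 6 may alkylate its own phenol ring and oligomerise, a second cation may attack 8, or hot acid may partly cleave the isopropyl ether. The fallback sets out from 6 and 9 and acylates before condensing. Schotten–Baumann acylation of the phenoxide of 6 (aq. NaOH, 0 °C) gives 2-{4-[(2,2-dimethylpropanoyl)oxy]phenyl}-2-hydroxyacetic acid F3, whose ring is no longer nucleophilic. Condensation of F3 with 5 under BF3·OEt2 in CH2Cl2 gives 10 directly. The fallback returns to the route at 10 and bypasses 8 and step 4.

**Step 8.** Dealkylation at the crowded O6 may be incomplete, warming may also remove the C5 methyl, and 18 may oxidise uncontrollably during isolation. The fallback sets out from 17 and reverses the order of oxidation and dealkylation. DDQ dehydrogenates 17 through its free pendant phenol to 5-methoxy-3-(4-oxocyclohexa-2,5-dien-1-ylidene)-4,7-diphenyl-6-(propan-2-yloxy)-1-benzofuran-2(3H)-one F4. Warm CF3CO2H then protonates the dienone oxygen, which places the positive charge on O6 and expels the secondary alkyl group by an SN1-type cleavage that a methyl group cannot follow. The fallback returns to the route at 19.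

## Further compounds

F1 | step 6 | methyl 2-[3,6-dibromo-2-hydroxy-5-methoxy-4-(propan-2-yloxy)phenyl]-2-(4-hydroxyphenyl)acetate (racemic) | COC(=O)C(c1ccc(O)cc1)c1c(O)c(Br)c(OC(C)C)c(OC)c1Br
F2 | step 5 | 4-[5-methoxy-2-oxo-7-phenyl-6-(propan-2-yloxy)-2,3-dihydro-1-benzofuran-3-yl]phenyl 2,2-dimethylpropanoate (racemic) | COc1cc2c(c(-c3ccccc3)c1OC(C)C)OC(=O)C2c1ccc(OC(=O)C(C)(C)C)cc1
F3 | step 3 | 2-{4-[(2,2-dimethylpropanoyl)oxy]phenyl}-2-hydroxyacetic acid (racemic) | CC(C)(C)C(=O)Oc1ccc(C(O)C(=O)O)cc1
F4 | step 8 | 5-methoxy-3-(4-oxocyclohexa-2,5-dien-1-ylidene)-4,7-diphenyl-6-(propan-2-yloxy)-1-benzofuran-2(3H)-one | COc1c(-c3ccccc3)c2c(c(-c3ccccc3)c1OC(C)C)OC(=O)C2=C1C=CC(=O)C=C1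
A1 | alternative 1 | 5-hydroxy-3-(4-hydroxyphenyl)-4,7-diphenyl-1-benzofuran-2,6-dione | OC1=C(c2ccccc2)C2=C(c3ccc(O)cc3)C(=O)OC2=C(c2ccccc2)C1=O
A2 | alternative 1 | 2-(3,4-dihydroxy-2,5-diphenylphenyl)-2-(4-hydroxyphenyl)acetic acid (racemic) | OC(=O)C(c1ccc(O)cc1)c1cc(-c2ccccc2)c(O)c(O)c1-c1ccccc1
A3 | alternative 2 | 4-methoxy-2,5-diphenyl-3-(propan-2-yloxy)phenol | Oc1cc(-c2ccccc2)c(OC)c(OC(C)C)c1-c1ccccc1
A4 | alternative 2 | 4-methoxy-2-phenyl-4-(1-phenylethenyl)-3-(propan-2-yloxy)cyclobut-2-en-1-one (racemic) | COC1(C(=C)c2ccccc2)C(OC(C)C)=C(c2ccccc2)C1=O
A5 | alternative 3 | 3-[4-(benzyloxy)phenyl]-5,6-dimethoxy-4,7-diphenyl-1-benzofuran-2(3H)-one (racemic) | COc1c(OC)c(-c2ccccc2)c2OC(=O)C(c3ccc(OCc4ccccc4)cc3)c2c1-c1ccccc1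
A6 | alternative 3 | 2-{[4-(benzyloxy)phenyl](hydroxy)methyl}-4,5-dimethoxy-3,6-diphenylphenol (racemic) | COc1c(OC)c(-c2ccccc2)c(O)c(C(O)c2ccc(OCc3ccccc3)cc2)c1-c1ccccc1
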